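The route rests on cutting the bond between the carbinol carbon C7 of the glycerol side chain and C1 of the outer 4-hydroxy-3,5-dimethoxyphenyl ring (ring E). In the key step an arylmagnesium bromide adds to an (R)-2-aryloxy-3-silyloxypropanal that already carries the complete protected furofuran. Magnesium is clamped between the aldehyde oxygen, the C8 ether oxygen and a flanking methoxy group of the inner 2,6-dimethoxyphenoxy ring (ring D), so that one operation joins the two halves and sets C7 threo to C8. The precursor aldehyde comes from a Mitsunobu inversion on a glycerate; its furofuran from an Evans succinate aldol–lactonisation and a rhodium carbenoid C–H insertion that places the ring D aryl endo.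

Key step: step 19

Remark: C7, C8 and C9 are the carbinol, aryloxy and hydroxymethyl carbons of the side chain; ring A is the guaiacyl ring, rings B and C are the two oxolanes, numbered as 3,7-dioxabicyclo[3.3.0]octane (C2 bears ring D, C6 bears ring A, C8 is the former lactone carbon). The target is read as (7R,8R)-threo, with the ring A aryl exo and the ring D aryl endo on the cis-fused bicycle. Compounds 1, 3, 4, 10, 21 and 26 are assumed to be bought.

Step 1
Reactants: 1 vanillin
Product: 2 3-methoxy-4-(triisopropylsilyloxy)benzaldehyde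
Conditions: TIPSCl, imidazole, DMF, rt
Reagents that add atoms: triisopropylsilyl chloride, CC(C)[Si](Cl)(C(C)C)C(C)C
Why: Imidazole-promoted O-silylation of the phenol, the TIPS aryl ether being chosen because it should survive LiOOH, borane, hydride and Grignard steps and fall only to fluoride at the end.

Step 2
Reactants: 3 (R)-4-benzyl-2-oxazolidinone; 4 methyl 4-chloro-4-oxobutanoate
Product: 5 (R)-4-benzyl-3-(4-methoxy-4-oxobutanoyl)oxazolidin-2-one
Conditions: n-BuLi, THF, −78 °C; then 4, −78 to 0 °C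
Reagents that add atoms: none
Why: N-acylation of the lithiated oxazolidinone by the acid chloride, which reacts far faster than the methyl ester.

Step 3
Reactants: 5 (R)-4-benzyl-3-(4-methoxy-4-oxobutanoyl)oxazolidin-2-one; 2 3-methoxy-4-(triisopropylsilyloxy)benzaldehyde
Product: 7 (R)-4-benzyl-3-{(2R,3R)-2-[3-methoxy-4-(triisopropylsilyloxy)phenyl]-5-oxotetrahydrofuran-3-carbonyl}oxazolidin-2-one (trans-lactone imide), via syn-aldol adduct 6 (not isolated)
Conditions: Bu2BOTf, i-Pr2NEt, CH2Cl2, −78 to 0 °C; 2, −78 to 0 °C; H2O2, pH 7 buffer, MeOH; then PPTS (cat.), CH2Cl2, rt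
Reagents that add atoms: none
Why: Evans syn-aldol through the Z-dibutylboron enolate, formed selectively at the imide α-CH2, and a Zimmerman–Traxler chair in which the aldehyde approaches the enolate face opposite the benzyl group of the (R)-auxiliary, which should set both new stereocentres as (R,R)-syn, after which the γ-hydroxy ester closes 5-exo-trig onto the methyl ester to the trans-4,5-disubstituted γ-lactone.

Step 4
Reactants: 7 trans-lactone imide
Product: 8 (2R,3R)-2-[3-methoxy-4-(triisopropylsilyloxy)phenyl]-5-oxotetrahydrofuran-3-carboxylic acid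
Conditions: LiOH, H2O2, THF/H2O, 0 °C; Na2SO3; then HCl to pH 2
Reagents that add atoms: hydrogen peroxide (as LiOOH), OO (one oxygen of the CO2H group)
Why: Peroxide-assisted auxiliary cleavage in which LiOOH attacks the exocyclic imide carbonyl chemoselectively, while acidification re-closes any ring-opened γ-hydroxy acid and the trans arrangement is also the thermodynamic one.

Step 5
Reactants: 8 (2R,3R)-paraconic acid
Product: 9 (4S,5R)-4-(hydroxymethyl)-5-[3-methoxy-4-(triisopropylsilyloxy)phenyl]dihydrofuran-2(3H)-one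
Conditions: BH3·SMe2, THF, 0 °C to rt; MeOH quench
Reagents that add atoms: none
Why: Borane reduces a carboxylic acid through its acyloxyborane much faster than a γ-lactone, so CO2H should become CH2OH without touching the ring or either stereocentre (the descriptor at C4 changes only by priority).

Step 6
Reactants: 10 4-(benzyloxy)-3,5-dimethoxybenzaldehyde
Product: 11 [4-(benzyloxy)-3,5-dimethoxyphenyl]methanol
Conditions: NaBH4, MeOH, 0 °C
Reagents that add atoms: none
Why: Simple borohydride reduction of an aromatic aldehyde.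

Step 7
Reactants: 11 [4-(benzyloxy)-3,5-dimethoxyphenyl]methanol
Product: 12 4-(benzyloxy)-3,5-dimethoxybenzyl 2,2,2-trichloroacetimidate
Conditions: Cl3CCN, DBU (cat.), CH2Cl2, 0 °C
Reagents that add atoms: trichloroacetonitrile, ClC(Cl)(Cl)C#N
Why: Base-catalysed addition of the benzylic alcohol to trichloroacetonitrile gives the acid-labile imidate donor.

Step 8
Reactants: 9 hydroxymethyl lactone; 12 trichloroacetimidate
Product: 13 (4S,5R)-4-({[4-(benzyloxy)-3,5-dimethoxybenzyl]oxy}methyl)-5-[3-methoxy-4-(triisopropylsilyloxy)phenyl]dihydrofuran-2(3H)-one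
Conditions: TMSOTf (cat.), CH2Cl2, −20 to 0 °C
Reagents that add atoms: none
Why: Acid-catalysed trichloroacetimidate benzylation through the stabilised 4-alkoxybenzyl cation works under non-basic conditions and so avoids the acyl shift to the primary alkoxide (translactonisation) that a Williamson etherification would provoke.

Step 9
Reactants: 13 benzyl ether lactone
Product: 15 (4S,5R)-3-diazo-4-({[4-(benzyloxy)-3,5-dimethoxybenzyl]oxy}methyl)-5-[3-methoxy-4-(triisopropylsilyloxy)phenyl]dihydrofuran-2(3H)-one, via 3-trifluoroacetyl lactone 14 (not isolated)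
Conditions: LiN(SiMe3)2, THF, −78 °C; CF3CO2CH2CF3; aq HCl work-up; then p-ABSA, Et3N, H2O, MeCN, rt
Reagents that add atoms: 4-acetamidobenzenesulfonyl azide (p-ABSA), CC(=O)Nc1ccc(cc1)S(=O)(=O)N=[N+]=[N-] (the N2 unit of 15); 2,2,2-trifluoroethyl trifluoroacetate, O=C(OCC(F)(F)F)C(F)(F)F (the trifluoroacetyl group of 14 only)
Why: Detrifluoroacetylative Regitz diazo transfer, in which Claisen trifluoroacetylation of the lithium enolate activates C3, the sulfonyl azide transfers N2 and the trifluoroacetyl group leaves as the N-sulfonyl amide, with C4 and C5 not involved.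

Step 10
Reactants: 15 diazo lactone
Product: 16 (1R,2S,5S,6R)-2-[4-(benzyloxy)-3,5-dimethoxyphenyl]-6-[3-methoxy-4-(triisopropylsilyloxy)phenyl]-3,7-dioxabicyclo[3.3.0]octan-8-one (2-aryl endo and 6-aryl exo)
Conditions: Rh2(OAc)4 (2 mol %), CH2Cl2, 40 °C, slow addition of 15
Reagents that add atoms: none
Why: Rhodium carbenoid 1,5 C–H insertion into the ether-activated benzylic C–H bond forms the C1–C2 bond and the second oxolane, necessarily cis-fused, and the aryl group on the inserting carbon should turn away from the carboxylate wall of the dirhodium unit that departs on the convex face, so that it ends endo and C1 and C2 are set relative to C5 and C6 of the lactone.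

Step 11
Reactants: 16 endo,exo-furofuranone
Product: 17 (R)-{(3S,4S,5S)-5-[4-(benzyloxy)-3,5-dimethoxyphenyl]-4-(hydroxymethyl)tetrahydrofuran-3-yl}[3-methoxy-4-(triisopropylsilyloxy)phenyl]methanol
Conditions: LiBH4, THF, 0 °C to rt
Reagents that add atoms: none
Why: LiBH4 reduces the lactone to the 1,4-diol without touching aryl silyl or benzyl ethers, and no stereocentre is affected.

Step 12
Reactants: 17 diol
Product: 19 (1S,2S,5S,6R)-2-[4-(benzyloxy)-3,5-dimethoxyphenyl]-6-[3-methoxy-4-(triisopropylsilyloxy)phenyl]-3,7-dioxabicyclo[3.3.0]octane, via primary mesylate 18 (not isolated)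
Conditions: MsCl, pyridine, CH2Cl2, 0 °C to rt
Reagents that add atoms: methanesulfonyl chloride, CS(=O)(=O)Cl (the mesyl group of 18 only; no atom of it remains in 19)
Why: Selective sulfonylation of the primary alcohol is followed by 5-exo-tet Williamson closure in which the benzylic hydroxyl is the nucleophile, so C6 keeps its configuration, and should that position ionise instead it would close to the same, thermodynamically preferred exo aryl.

Step 13
Reactants: 19 benzyl-protected furofuran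
Product: 20 2,6-dimethoxy-4-{(1S,2S,5S,6R)-6-[3-methoxy-4-(triisopropylsilyloxy)phenyl]-3,7-dioxabicyclo[3.3.0]octan-2-yl}phenol
Conditions: H2 (1 atm), Pd/C (10%), EtOAc, rt
Reagents that add atoms: none
Why: Hydrogenolysis of the aryl benzyl ether should be much faster than that of the dialkyl benzylic C–O bonds of the bicycle under neutral conditions at 1 atm, so only the ring D phenol is unmasked.

Step 14
Reactants: 21 methyl (S)-2,2-dimethyl-1,3-dioxolane-4-carboxylate
Product: 22 methyl (S)-2,3-dihydroxypropanoate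
Conditions: AcOH/H2O (4:1), 40 °C
Reagents that add atoms: none
Why: Acid-catalysed acetal hydrolysis under conditions too mild to hydrolyse the methyl ester or to racemise C2.

Step 15
Reactants: 22 methyl (S)-2,3-dihydroxypropanoate
Product: 23 methyl (S)-3-[(tert-butyldiphenylsilyl)oxy]-2-hydroxypropanoate
Conditions: TBDPSCl, imidazole, CH2Cl2, −10 to 0 °C
Reagents that add atoms: tert-butyldiphenylsilyl chloride, CC(C)(C)[Si](Cl)(c1ccccc1)c1ccccc1
Why: The bulky silyl chloride reacts selectively at the primary hydroxyl, and TBDPS is chosen because it does not chelate and survives i-Bu2AlH and Grignard reagents.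

Step 16
Reactants: 20 furofuran phenol; 23 methyl (S)-3-[(tert-butyldiphenylsilyl)oxy]-2-hydroxypropanoate
Product: 24 methyl (R)-3-[(tert-butyldiphenylsilyl)oxy]-2-(2,6-dimethoxy-4-{(1S,2S,5S,6R)-6-[3-methoxy-4-(triisopropylsilyloxy)phenyl]-3,7-dioxabicyclo[3.3.0]octan-2-yl}phenoxy)propanoate
Conditions: PPh3, DIAD, THF, 0 °C to rt
Reagents that add atoms: none
Why: Mitsunobu etherification, in which the phenol (pKa about 10) displaces the oxyphosphonium of the α-hydroxy ester by SN2 with inversion, turning the (S)-carbinol into the (R)-aryl ether that is C8 of the target.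

Step 17
Reactants: 24 aryloxy ester
Product: 25 (R)-3-[(tert-butyldiphenylsilyl)oxy]-2-(2,6-dimethoxy-4-{(1S,2S,5S,6R)-6-[3-methoxy-4-(triisopropylsilyloxy)phenyl]-3,7-dioxabicyclo[3.3.0]octan-2-yl}phenoxy)propanal
Conditions: i-Bu2AlH, CH2Cl2, −78 °C; MeOH, then aq potassium sodium tartrate
Reagents that add atoms: none
Why: Low-temperature i-Bu2AlH reduction should stop at the aldehyde because the aluminium hemiacetal of an α-alkoxy ester is chelate-stabilised until the quench, and C8 is kept by working cold and using the aldehyde crude.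

Step 18
Reactants: 26 4-bromo-2,6-dimethoxyphenol
Product: 27 (4-bromo-2,6-dimethoxyphenoxy)(tert-butyl)dimethylsilane
Conditions: TBSCl, imidazole, DMF, rt
Reagents that add atoms: tert-butyldimethylsilyl chloride, CC(C)(C)[Si](C)(C)Cl
Why: Imidazole-promoted silylation of the hindered phenol masks the acidic OH before halogen–lithium exchange.

Step 19
Reactants: 27 (4-bromo-2,6-dimethoxyphenoxy)(tert-butyl)dimethylsilane; 25 (R)-α-aryloxy aldehyde
Product: 30 (1R,2R)-3-[(tert-butyldiphenylsilyl)oxy]-1-[4-(tert-butyldimethylsilyloxy)-3,5-dimethoxyphenyl]-2-(2,6-dimethoxy-4-{(1S,2S,5S,6R)-6-[3-methoxy-4-(triisopropylsilyloxy)phenyl]-3,7-dioxabicyclo[3.3.0]octan-2-yl}phenoxy)propan-1-ol (protected threo alcohol), via aryllithium 28 (not isolated), via arylmagnesium bromide 29 (not isolated)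
Conditions: 27, t-BuLi (2 equiv), Et2O, −78 °C; MgBr2·OEt2 (excess), −78 to 0 °C; then 25 in CH2Cl2, −78 °C; aq NH4Cl
Reagents that add atoms: tert-butyllithium, [Li]C(C)(C)C (lithium of 28 only); magnesium bromide etherate, Br[Mg]Br (MgBr of 29 only); no atom of either remains in 30
Why: Bromine–lithium exchange and transmetalation give a tetrahydrofuran-free arylmagnesium bromide, while MgBr2 binds the aldehyde oxygen and the C8 aryl ether oxygen in a five-membered Cram chelate that a flanking methoxy group of ring D can reinforce; the aryl group is then delivered to the Re face of C7, anti to the C9H2OTBDPS arm, forming the C7–C1(ring E) bond. The closest known reaction type is the chelation-controlled Grignard addition to α-alkoxy aldehydes (Cram cyclic model). No ring is closed. The one new stereocentre, C7, is controlled by the existing C8 centre through the chelate and should come out 7R, that is syn (threo) to the C8 oxygen. The step needs threo over the erythro product of the open Felkin–Anh pathway, and the substrate secures this by offering only the α-oxygen pocket for chelation (the ring D ether oxygen is twisted out of conjugation by its two ortho methoxy groups and is therefore ether-like in basicity, whereas the bulky TBDPS ether on O9 cannot form the competing six-membered chelate) in an Et2O/CH2Cl2 medium free of strong donor solvents. The aldehyde is the only electrophile present, and the low basicity of the aryl Grignard reagent at −78 °C protects the epimerisable C8 centre.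

Step 20
Reactants: 30 protected threo alcohol
Product: 31 (1R,2R)-1-(4-hydroxy-3,5-dimethoxyphenyl)-2-{4-[(1S,2S,5S,6R)-6-(4-hydroxy-3-methoxyphenyl)-3,7-dioxabicyclo[3.3.0]octan-2-yl]-2,6-dimethoxyphenoxy}propane-1,3-diol (target)
Conditions: Bu4NF, AcOH, THF, 0 °C to rt
Reagents that add atoms: none
Why: Fluoride cleaves the two aryl silyl ethers and the primary TBDPS ether in one operation, the acetic acid buffer keeping the medium from becoming basic enough to form quinone methides from the freed 4-hydroxybenzylic units or to epimerise the endo aryl centre.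

Compound list
1 | vanillin | COc1cc(C=O)ccc1O | starting material
2 | 3-methoxy-4-(triisopropylsilyloxy)benzaldehyde | COc1cc(C=O)ccc1O[Si](C(C)C)(C(C)C)C(C)C | intermediate
3 | (R)-4-benzyl-2-oxazolidinone | O=C1OC[C@@H](Cc2ccccc2)N1 | starting material
4 | methyl 4-chloro-4-oxobutanoate | COC(=O)CCC(=O)Cl | starting material
5 | (R)-4-benzyl-3-(4-methoxy-4-oxobutanoyl)oxazolidin-2-one | COC(=O)CCC(=O)N1[C@H](Cc2ccccc2)COC1=O | intermediate
6 | methyl (3R)-4-[(R)-4-benzyl-2-oxooxazolidin-3-yl]-3-{(R)-hydroxy[3-methoxy-4-(triisopropylsilyloxy)phenyl]methyl}-4-oxobutanoate (syn-aldol adduct) | COC(=O)C[C@@H](C(=O)N1[C@H](Cc2ccccc2)COC1=O)[C@@H](O)c1ccc(O[Si](C(C)C)(C(C)C)C(C)C)c(OC)c1 | intermediate (not isolated)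
7 | (R)-4-benzyl-3-{(2R,3R)-2-[3-methoxy-4-(triisopropylsilyloxy)phenyl]-5-oxotetrahydrofuran-3-carbonyl}oxazolidin-2-one | O=C1C[C@@H](C(=O)N2[C@H](Cc3ccccc3)COC2=O)[C@H](c2ccc(O[Si](C(C)C)(C(C)C)C(C)C)c(OC)c2)O1 | intermediate
8 | (2R,3R)-2-[3-methoxy-4-(triisopropylsilyloxy)phenyl]-5-oxotetrahydrofuran-3-carboxylic acid | O=C1C[C@@H](C(=O)O)[C@H](c2ccc(O[Si](C(C)C)(C(C)C)C(C)C)c(OC)c2)O1 | intermediate
9 | (4S,5R)-4-(hydroxymethyl)-5-[3-methoxy-4-(triisopropylsilyloxy)phenyl]dihydrofuran-2(3H)-one | O=C1C[C@@H](CO)[C@H](c2ccc(O[Si](C(C)C)(C(C)C)C(C)C)c(OC)c2)O1 | intermediate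
10 | 4-(benzyloxy)-3,5-dimethoxybenzaldehyde | COc1cc(C=O)cc(OC)c1OCc1ccccc1 | starting material
11 | [4-(benzyloxy)-3,5-dimethoxyphenyl]methanol | COc1cc(CO)cc(OC)c1OCc1ccccc1 | intermediate
12 | 4-(benzyloxy)-3,5-dimethoxybenzyl 2,2,2-trichloroacetimidate | COc1cc(COC(=N)C(Cl)(Cl)Cl)cc(OC)c1OCc1ccccc1 | intermediate
13 | (4S,5R)-4-({[4-(benzyloxy)-3,5-dimethoxybenzyl]oxy}methyl)-5-[3-methoxy-4-(triisopropylsilyloxy)phenyl]dihydrofuran-2(3H)-one | O=C1C[C@@H](COCc2cc(OC)c(OCc3ccccc3)c(OC)c2)[C@H](c2ccc(O[Si](C(C)C)(C(C)C)C(C)C)c(OC)c2)O1 | intermediate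
14 | 3-(trifluoroacetyl) derivative of 13 (C3 epimers or enol) | O=C1C(C(=O)C(F)(F)F)[C@@H](COCc2cc(OC)c(OCc3ccccc3)c(OC)c2)[C@H](c2ccc(O[Si](C(C)C)(C(C)C)C(C)C)c(OC)c2)O1 | intermediate (not isolated)
15 | (4S,5R)-3-diazo-4-({[4-(benzyloxy)-3,5-dimethoxybenzyl]oxy}methyl)-5-[3-methoxy-4-(triisopropylsilyloxy)phenyl]dihydrofuran-2(3H)-one | O=C1C(=[N+]=[N-])[C@@H](COCc2cc(OC)c(OCc3ccccc3)c(OC)c2)[C@H](c2ccc(O[Si](C(C)C)(C(C)C)C(C)C)c(OC)c2)O1 | intermediate
16 | (1R,2S,5S,6R)-2-[4-(benzyloxy)-3,5-dimethoxyphenyl]-6-[3-methoxy-4-(triisopropylsilyloxy)phenyl]-3,7-dioxabicyclo[3.3.0]octan-8-one | COc1cc([C@@H]2OC(=O)[C@@H]3[C@H]2CO[C@@H]3c2cc(OC)c(OCc3ccccc3)c(OC)c2)ccc1O[Si](C(C)C)(C(C)C)C(C)C | intermediate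
17 | (R)-{(3S,4S,5S)-5-[4-(benzyloxy)-3,5-dimethoxyphenyl]-4-(hydroxymethyl)tetrahydrofuran-3-yl}[3-methoxy-4-(triisopropylsilyloxy)phenyl]methanol | COc1cc([C@H](O)[C@@H]2CO[C@H](c3cc(OC)c(OCc4ccccc4)c(OC)c3)[C@@H]2CO)ccc1O[Si](C(C)C)(C(C)C)C(C)C | intermediate
18 | [(2S,3S,4S)-2-[4-(benzyloxy)-3,5-dimethoxyphenyl]-4-{(R)-hydroxy[3-methoxy-4-(triisopropylsilyloxy)phenyl]methyl}tetrahydrofuran-3-yl]methyl methanesulfonate | COc1cc([C@H](O)[C@@H]2CO[C@H](c3cc(OC)c(OCc4ccccc4)c(OC)c3)[C@@H]2COS(C)(=O)=O)ccc1O[Si](C(C)C)(C(C)C)C(C)C | intermediate (not isolated)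
19 | (1S,2S,5S,6R)-2-[4-(benzyloxy)-3,5-dimethoxyphenyl]-6-[3-methoxy-4-(triisopropylsilyloxy)phenyl]-3,7-dioxabicyclo[3.3.0]octane | COc1cc([C@@H]2OC[C@@H]3[C@H]2CO[C@@H]3c2cc(OC)c(OCc3ccccc3)c(OC)c2)ccc1O[Si](C(C)C)(C(C)C)C(C)C | intermediate
20 | 2,6-dimethoxy-4-{(1S,2S,5S,6R)-6-[3-methoxy-4-(triisopropylsilyloxy)phenyl]-3,7-dioxabicyclo[3.3.0]octan-2-yl}phenol | COc1cc([C@@H]2OC[C@@H]3[C@H]2CO[C@@H]3c2cc(OC)c(O)c(OC)c2)ccc1O[Si](C(C)C)(C(C)C)C(C)C | intermediate
21 | methyl (S)-2,2-dimethyl-1,3-dioxolane-4-carboxylate | COC(=O)[C@@H]1COC(C)(C)O1 | starting material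
22 | methyl (S)-2,3-dihydroxypropanoate | COC(=O)[C@@H](O)CO | intermediate
23 | methyl (S)-3-[(tert-butyldiphenylsilyl)oxy]-2-hydroxypropanoate | COC(=O)[C@@H](O)CO[Si](c1ccccc1)(c1ccccc1)C(C)(C)C | intermediate
24 | methyl (R)-3-[(tert-butyldiphenylsilyl)oxy]-2-(2,6-dimethoxy-4-{(1S,2S,5S,6R)-6-[3-methoxy-4-(triisopropylsilyloxy)phenyl]-3,7-dioxabicyclo[3.3.0]octan-2-yl}phenoxy)propanoate | COc1cc([C@@H]2OC[C@@H]3[C@H]2CO[C@@H]3c2cc(OC)c(O[C@H](CO[Si](c3ccccc3)(c3ccccc3)C(C)(C)C)C(=O)OC)c(OC)c2)ccc1O[Si](C(C)C)(C(C)C)C(C)C | intermediate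
25 | (R)-3-[(tert-butyldiphenylsilyl)oxy]-2-(2,6-dimethoxy-4-{(1S,2S,5S,6R)-6-[3-methoxy-4-(triisopropylsilyloxy)phenyl]-3,7-dioxabicyclo[3.3.0]octan-2-yl}phenoxy)propanal | COc1cc([C@@H]2OC[C@@H]3[C@H]2CO[C@@H]3c2cc(OC)c(O[C@H](CO[Si](c3ccccc3)(c3ccccc3)C(C)(C)C)C=O)c(OC)c2)ccc1O[Si](C(C)C)(C(C)C)C(C)C | intermediate
26 | 4-bromo-2,6-dimethoxyphenol | COc1cc(Br)cc(OC)c1O | starting material
27 | (4-bromo-2,6-dimethoxyphenoxy)(tert-butyl)dimethylsilane | COc1cc(Br)cc(OC)c1O[Si](C)(C)C(C)(C)C | intermediate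
28 | [4-(tert-butyldimethylsilyloxy)-3,5-dimethoxyphenyl]lithium | COc1cc([Li])cc(OC)c1O[Si](C)(C)C(C)(C)C | intermediate (not isolated)
29 | [4-(tert-butyldimethylsilyloxy)-3,5-dimethoxyphenyl]magnesium bromide | COc1cc([Mg]Br)cc(OC)c1O[Si](C)(C)C(C)(C)C | intermediate (not isolated)
30 | (1R,2R)-3-[(tert-butyldiphenylsilyl)oxy]-1-[4-(tert-butyldimethylsilyloxy)-3,5-dimethoxyphenyl]-2-(2,6-dimethoxy-4-{(1S,2S,5S,6R)-6-[3-methoxy-4-(triisopropylsilyloxy)phenyl]-3,7-dioxabicyclo[3.3.0]octan-2-yl}phenoxy)propan-1-ol | COc1cc([C@@H]2OC[C@@H]3[C@H]2CO[C@@H]3c2cc(OC)c(O[C@H](CO[Si](c3ccccc3)(c3ccccc3)C(C)(C)C)[C@H](O)c3cc(OC)c(O[Si](C)(C)C(C)(C)C)c(OC)c3)c(OC)c2)ccc1O[Si](C(C)C)(C(C)C)C(C)C | intermediate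
31 | (1R,2R)-1-(4-hydroxy-3,5-dimethoxyphenyl)-2-{4-[(1S,2S,5S,6R)-6-(4-hydroxy-3-methoxyphenyl)-3,7-dioxabicyclo[3.3.0]octan-2-yl]-2,6-dimethoxyphenoxy}propane-1,3-diol | COc1cc([C@@H]2OC[C@@H]3[C@H]2CO[C@@H]3c2cc(OC)c(O[C@H](CO)[C@H](O)c3cc(OC)c(O)c(OC)c3)c(OC)c2)ccc1O | target

Total step count: 20. Longest linear sequence: 14 steps (steps 1, 3, 4, 5, 8, 9, 10, 11, 12, 13, 16, 17, 19, 20).

Steps most likely to fail

Step 19. The open Felkin–Anh pathway may compete with the magnesium chelate and erode the threo preference, and the α-aryloxy aldehyde may epimerise at C8 before it is consumed. The fallback sets out from 24 and sets C7 by hydride delivery instead of aryl delivery. Ester 24 would be converted with MeNH(OMe)·HCl and i-PrMgCl (THF, −20 °C) into the Weinreb amide F1. Addition of aryllithium 28 (Et2O/THF, −78 °C) should then form the same C7–aryl bond by acylation and give the aryl ketone F2. Reduction with the bulky, non-chelating K[HB(s-Bu)3] (THF, −78 °C) should follow the Felkin–Anh polar model with the aryloxy group anti to the incoming hydride. Because hydride and aryl have exchanged roles relative to the aldehyde addition, this open transition state leads to the threo (7R,8R) alcohol, and the route is rejoined at 30.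

Step 10. The carbenoid may be diverted into a 1,2-hydride shift to the butenolide or into attack on the electron-rich ring D arene, or the insertion may proceed with poor endo selectivity at C2. The fallback sets out from 9 and builds the second oxolane by ionic hydrogenation of a lactol.
- Alcohol 9 would be silylated (TBSCl, imidazole, DMF) to the silyl ether F3.
- The lithium enolate of F3 (LiN(SiMe3)2, THF, −78 °C) would be added to aldehyde 10 to give the aldol adduct F4 as a mixture at C3 and the carbinol carbon.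
- Dess–Martin oxidation would give the β-keto lactone F5, whose C3 centre equilibrates through the enol.
- HF·pyridine (THF, 0 °C) should remove the primary TBS group, after which the free alcohol closes onto the aryl ketone from the cis-disposed epimer to give the bicyclic lactol F6.
- Et3SiH and BF3·OEt2 (CH2Cl2, −78 °C) should reduce the derived oxocarbenium ion by hydride attack on the convex face, leaving the aryl group endo, and the route is rejoined at 16.

Step 16. Displacement of the oxyphosphonium ion by the di-ortho-substituted phenol may be slow enough for β-elimination to the acrylate or alkylation of the hydrazine dicarboxylate to take over. The fallback sets out from 23 and replaces the redox condensation by a sulfonate displacement. Alcohol 23 would be converted with Tf2O and 2,6-lutidine (CH2Cl2, −78 °C) into the triflate F7. The potassium phenoxide of 20 (K2CO3, MeCN, 0 °C) should then displace it by SN2 with inversion, and the route is rejoined at 24.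

Further compounds
F1 | step 19 | (R)-3-[(tert-butyldiphenylsilyl)oxy]-2-(2,6-dimethoxy-4-{(1S,2S,5S,6R)-6-[3-methoxy-4-(triisopropylsilyloxy)phenyl]-3,7-dioxabicyclo[3.3.0]octan-2-yl}phenoxy)-N-methoxy-N-methylpropanamide | COc1cc([C@@H]2OC[C@@H]3[C@H]2CO[C@@H]3c2cc(OC)c(O[C@H](CO[Si](c3ccccc3)(c3ccccc3)C(C)(C)C)C(=O)N(C)OC)c(OC)c2)ccc1O[Si](C(C)C)(C(C)C)C(C)C
F2 | step 19 | (R)-3-[(tert-butyldiphenylsilyl)oxy]-1-[4-(tert-butyldimethylsilyloxy)-3,5-dimethoxyphenyl]-2-(2,6-dimethoxy-4-{(1S,2S,5S,6R)-6-[3-methoxy-4-(triisopropylsilyloxy)phenyl]-3,7-dioxabicyclo[3.3.0]octan-2-yl}phenoxy)propan-1-one | COc1cc([C@@H]2OC[C@@H]3[C@H]2CO[C@@H]3c2cc(OC)c(O[C@H](CO[Si](c3ccccc3)(c3ccccc3)C(C)(C)C)C(=O)c3cc(OC)c(O[Si](C)(C)C(C)(C)C)c(OC)c3)c(OC)c2)ccc1O[Si](C(C)C)(C(C)C)C(C)C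
F3 | step 10 | (4S,5R)-4-{[(tert-butyldimethylsilyl)oxy]methyl}-5-[3-methoxy-4-(triisopropylsilyloxy)phenyl]dihydrofuran-2(3H)-one | O=C1C[C@@H](CO[Si](C)(C)C(C)(C)C)[C@H](c2ccc(O[Si](C(C)C)(C(C)C)C(C)C)c(OC)c2)O1
F4 | step 10 | (4S,5R)-3-{[4-(benzyloxy)-3,5-dimethoxyphenyl](hydroxy)methyl}-4-{[(tert-butyldimethylsilyl)oxy]methyl}-5-[3-methoxy-4-(triisopropylsilyloxy)phenyl]dihydrofuran-2(3H)-one (mixture at C3 and the carbinol carbon) | O=C1C(C(O)c2cc(OC)c(OCc3ccccc3)c(OC)c2)[C@@H](CO[Si](C)(C)C(C)(C)C)[C@H](c2ccc(O[Si](C(C)C)(C(C)C)C(C)C)c(OC)c2)O1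
F5 | step 10 | (4S,5R)-3-[4-(benzyloxy)-3,5-dimethoxybenzoyl]-4-{[(tert-butyldimethylsilyl)oxy]methyl}-5-[3-methoxy-4-(triisopropylsilyloxy)phenyl]dihydrofuran-2(3H)-one | O=C1C(C(=O)c2cc(OC)c(OCc3ccccc3)c(OC)c2)[C@@H](CO[Si](C)(C)C(C)(C)C)[C@H](c2ccc(O[Si](C(C)C)(C(C)C)C(C)C)c(OC)c2)O1
F6 | step 10 | (1R,5S,6R)-2-[4-(benzyloxy)-3,5-dimethoxyphenyl]-2-hydroxy-6-[3-methoxy-4-(triisopropylsilyloxy)phenyl]-3,7-dioxabicyclo[3.3.0]octan-8-one (anomers at C2) | COc1cc([C@@H]2OC(=O)[C@@H]3[C@H]2COC3(O)c2cc(OC)c(OCc3ccccc3)c(OC)c2)ccc1O[Si](C(C)C)(C(C)C)C(C)C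
F7 | step 16 | methyl (S)-3-[(tert-butyldiphenylsilyl)oxy]-2-{[(trifluoromethyl)sulfonyl]oxy}propanoate | COC(=O)[C@@H](OS(=O)(=O)C(F)(F)F)CO[Si](c1ccccc1)(c1ccccc1)C(C)(C)C
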